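Set beside the 25 h of each run, target and isomer of the product exchange on a short clock in the closed flask delta, and starting material enters the catalyst's round on a shorter clock still: their half-lives are 3.34 h and 0.49 h, the second by forward binding with the other concentrations held at their charge .

| flask | starting material | free catalyst | remark | time |
|---|---|---|---|---|
| beta | 0.14 M | 0.1 mol% | a single well-mixed tank run continuously and read at steady state, 25 h in it on average |  |
| delta | 0.14 M | 0.1 mol% | everything together in a closed stirred flask, run for 25 h | 25 h |
| zeta | 0.14 M (fed, over 20.0 h) | 0.1 mol% | a stirred flask in which starting material is dosed at a steady rate over 20.0 h without added volume, worked up at 25 h | 25 h |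

    catalyst intermediate B → free catalyst + target (k1 = 69 min⁻¹)
    starting material + free catalyst ⇌ catalyst intermediate A (K2 = 22 M⁻¹, k2 = 170 M⁻¹ min⁻¹)
    target ⇌ isomer of the product (K3 = 5.2, k3 = 0.0029 min⁻¹)
    2 catalyst intermediate B → spent catalyst (k4 = 79 M⁻¹ min⁻¹)
    catalyst intermediate A ⇌ catalyst intermediate B (K5 = 26, k5 = 22 min⁻¹)

- the set-up with the highest share of target in all that became target or isomer of the product, at the outlet or at the end ("none" if the first two lie within 2 percentage points) (beta / delta / zeta / none)
- share of target in all that became target or isomer of the product, at the outlet or at the end, beta
- share of target in all that became target or isomer of the product, at the outlet or at the end, delta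
- share of target in all that became target or isomer of the product, at the outlet or at the end, zeta

- a species is counted by the starting material in it: one spent catalyst counts as two
- a step written with two of one species runs at k times the square of its concentration and takes two of it each time
- the stated concentrations are those of everything mixed, before any reaction; amounts are the same in each set-up
- the feed brings no volume worth counting
- run time (delta): 25 h

I carried one number, 4.82 h, the relaxation time τ of the pair, which is the reciprocal of the sum of the forward and backward constants of the isomerisation. In τ the excess of the target share s over its equilibrium value s∞ falls by a factor e, and s∞ is 16.1 %, from the equilibrium constant of that step.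

In the first minutes of delta the round runs fast, for catalyst intermediate B lives 0.0145 min before it releases target, so target is what the round delivers and s starts at its top. In the middle, I had for starting material only the as-charged figure of 0.49 h, which takes the catalyst as wholly free and counts no return, so the flask's own uptake had to be slower than that; but the figure is shorter than the forward half-life of target, 4.0 h, by a wide enough gap that I expected target to pile up before it drained. At the end, delta has run 5.19 lifetimes, which leaves 0.559 % of the excess; this is thermodynamic rather than kinetic control, and I reckoned 16.6 %.

The tank beta has exponentially distributed ages with mean θ, here 25 h, and averaging the decay over them divides the excess by one plus θ/τ, which gave me 29.7 %. In zeta, target is born evenly over 20.0 h, so I averaged the decay over that span and then let it run to the end, which gave 23.2 %. My choice was beta.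

The forecast named beta, with 29.7 % for beta, 16.8 % for delta and 24.7 % for zeta, holding that “dosing leaves the late-made target fresher”; its zeta stands above mine.

The simulation gave 29.7 % for beta, 16.8 % for delta and 25.0 % for zeta, so the best was beta, and delta ended with 2.42 % of its catalyst spent.

In delta, half of the making of catalyst intermediate B was done by 1.17 h, and counted from there the flask ran 4.94 lifetimes. The same flask read at 6.0 h had run 1.00 lifetimes on that count, which gives a share of 46.9 %, and the reading there was 49.8 %, with target at 49.5 % and isomer of the product at 49.9 %.

(All constants are made up; what happens was integrated by code.)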